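## Retrosynthetic overview

1. Target ⇐ Si–O cleavage ⇐ ring-closing metathesis of a vinyl/isopropenyl diene; the 10-membered carbocycle with its Z C4=C5 olefin is the last ring formed.
2. Diene ⇐ Mitsunobu angeloylation with inversion at C8 ⇐ zinc Barbier union (C7–C8 bond, exo-methylene lactone unveiled) of a west bromobutenolide with an east keto aldehyde.
3. West fragment: the γ-lactone (C6) comes intact from (S)-5-(hydroxymethyl)butyrolactone; vinyl by Wittig; butenolide and CH2Br by selenide / formaldehyde aldol / selenoxide elimination / Appel.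
4. East fragment: C10 from (R)-lactic acid by Seebach alkylation; ozonolysis and lactonisation; the C2–C4 isopropenyl arm by Grignard addition; oxidation to the C8 aldehyde.
5. Ring order: butyrolactone (chiral pool) → butenolide → α-methylene lactone (Barbier) → cyclodecene (metathesis).

Assumption: atom labels C1–C15 follow germacrane numbering (C1 ketone, C4=C5 ring olefin, C6 lactone O–CH, C7 ring-fusion CH, C8 ester carbinol, C10 tertiary carbinol); the target is read as 6R,7R,8R,10S with a Z ring olefin and a Z (angelate) ester.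

## Route

**East fragment (steps 1–7)**

Step 1
Reactants: 1 (R)-lactic acid
Product: 2 (2R,5R)-2-tert-butyl-5-methyl-1,3-dioxolan-4-one
Conditions: pivalaldehyde, TsOH·H2O (cat.), H2SO4 (cat.), pentane, reflux, Dean–Stark; recrystallise from pentane at −78 °C
Reagents that add atoms: pivalaldehyde, CC(C)(C)C=O
Why: Acid-catalysed acetalisation (Seebach self-regeneration of stereocentres); the cis acetal, whose new centre (2R) is set by the lactate centre under equilibrating conditions, crystallises pure.

Step 2
Reactants: 2 (2R,5R)-2-tert-butyl-5-methyl-1,3-dioxolan-4-one; 3 allyl bromide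
Product: 5 (2R,5S)-5-allyl-2-tert-butyl-5-methyl-1,3-dioxolan-4-one, via lithium enolate 4 (not isolated)
Conditions: LiN(iPr)2, THF, −78 °C; then 3, −78 to −30 °C
Reagents that add atoms: none
Why: Enolate alkylation in which allyl bromide attacks the planar enolate on the face opposite the tert-butyl group, regenerating the quaternary centre (future C10, S) with overall retention.

Step 3
Reactants: 5 (2R,5S)-5-allyl-2-tert-butyl-5-methyl-1,3-dioxolan-4-one
Product: 6 (2R,5S)-2-tert-butyl-5-methyl-5-(2-oxoethyl)-1,3-dioxolan-4-one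
Conditions: O3, CH2Cl2, −78 °C; then PPh3, −78 °C to rt
Reagents that add atoms: ozone, [O-][O+]=O
Why: Ozonolysis with reductive work-up cleaves the only olefin to the aldehyde (future C8) while the acylal ring is inert to ozone.

Step 4
Reactants: 6 (2R,5S)-2-tert-butyl-5-methyl-5-(2-oxoethyl)-1,3-dioxolan-4-one
Product: 8 (3S)-3-hydroxy-3-methyloxolan-2-one, via hydroxyethyl dioxolanone 7 (not isolated)
Conditions: NaBH4, MeOH, −20 °C; then 1 M HCl to pH 2, rt
Reagents that add atoms: none
Why: Borohydride reduction of the aldehyde followed by 5-exo transacylation (lactonisation) onto the activated dioxolanone carbonyl, which expels pivalaldehyde and leaves the quaternary centre untouched.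

Step 5
Reactants: 8 (3S)-3-hydroxy-3-methyloxolan-2-one
Product: 9 (3S)-3-methyl-3-[(triethylsilyl)oxy]oxolan-2-one
Conditions: Et3SiOTf, 2,6-lutidine, CH2Cl2, −78 to 0 °C
Reagents that add atoms: triethylsilyl trifluoromethanesulfonate, CC[Si](CC)(CC)OS(=O)(=O)C(F)(F)F
Why: Silyl ether formation with the reactive silyl triflate protects the hindered tertiary alcohol so that the later β-oxygenated aldehyde cannot dehydrate or undergo retro-aldol cleavage.

Step 6
Reactants: 9 (3S)-3-methyl-3-[(triethylsilyl)oxy]oxolan-2-one; 10 4-bromo-2-methylbut-1-ene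
Product: 12 (3S)-1-hydroxy-3,7-dimethyl-3-[(triethylsilyl)oxy]oct-7-en-4-one, via Grignard reagent 11 (not isolated)
Conditions: 10, Mg turnings, THF, rt; add to 9 (1.15 equiv of 11), THF, −78 °C; H2O quench at −78 °C
Reagents that add atoms: none
Why: Grignard addition to a lactone stops after one addition because the magnesium lactolate of this α-quaternary lactone is stable at −78 °C and is protonated before it can open and react again.

Step 7
Reactants: 12 (3S)-1-hydroxy-3,7-dimethyl-3-[(triethylsilyl)oxy]oct-7-en-4-one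
Product: 13 (3S)-3,7-dimethyl-4-oxo-3-[(triethylsilyl)oxy]oct-7-enal
Conditions: Dess–Martin periodinane, CH2Cl2, 0 °C to rt
Reagents that add atoms: none
Why: Dess–Martin oxidation of the primary alcohol (the open form of any cyclic hemiketal) is neutral and leaves the silyl ether, ketone and 1,1-disubstituted olefin alone.

**West fragment (steps 8–13)**

Step 8
Reactants: 14 (5S)-5-(hydroxymethyl)oxolan-2-one
Product: 15 (2S)-5-oxooxolane-2-carbaldehyde
Conditions: Dess–Martin periodinane, CH2Cl2, rt; non-aqueous work-up, used at once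
Reagents that add atoms: none
Why: Dess–Martin oxidation under neutral, water-free conditions gives the hydrate-prone α-acyloxy aldehyde without epimerising the future C6.

Step 9
Reactants: 15 (2S)-5-oxooxolane-2-carbaldehyde
Product: 16 (5S)-5-vinyloxolan-2-one
Conditions: Ph3PCH3Br, KN(SiMe3)2, THF, −78 to 0 °C
Reagents that add atoms: methyltriphenylphosphonium bromide, C[P+](c1ccccc1)(c1ccccc1)c1ccccc1.[Br-]
Why: Wittig methylenation with a slight deficit of base converts the aldehyde to the vinyl group at low temperature, faster than the ylide attacks the lactone or epimerises the α-oxygenated centre.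

Step 10
Reactants: 16 (5S)-5-vinyloxolan-2-one
Product: 18 (5S)-3-(phenylselanyl)-5-vinyloxolan-2-one (C3 epimer mixture), via lithium enolate 17 (not isolated)
Conditions: LiN(iPr)2, THF, −78 °C; cannulate into PhSeBr, THF, −78 °C
Reagents that add atoms: phenylselanyl bromide, Br[Se]c1ccccc1
Why: α-Selenenylation of the lactone enolate is much faster at −78 °C than addition of the selenyl halide to the vinyl group; the new C3 centre is removed later.

Step 11
Reactants: 18 (5S)-3-(phenylselanyl)-5-vinyloxolan-2-one; 19 formaldehyde (gas from cracked paraformaldehyde)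
Product: 21 (5S)-3-(hydroxymethyl)-3-(phenylselanyl)-5-vinyloxolan-2-one (C3 epimer mixture), via lithium enolate 20 (not isolated)
Conditions: LiN(iPr)2, THF, −78 °C; 19, −78 °C; AcOH quench at −78 °C
Reagents that add atoms: none
Why: Aldol addition of the selenium-stabilised enolate to formaldehyde installs C13 at the oxidation level needed for the allylic bromide, and the cold acid quench prevents retro-aldol.

Step 12
Reactants: 21 (5S)-3-(hydroxymethyl)-3-(phenylselanyl)-5-vinyloxolan-2-one
Product: 23 (5R)-3-(hydroxymethyl)-5-vinylfuran-2(5H)-one, via selenoxide 22 (not isolated)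
Conditions: 30% H2O2, CH2Cl2, 0 °C to rt
Reagents that add atoms: none
Why: Selenide oxidation then selenoxide syn-elimination, which goes into the ring (away from the carbinol carbon) to give the conjugated butenolide under base-free conditions that do not touch the labile C6–H.

Step 13
Reactants: 23 (5R)-3-(hydroxymethyl)-5-vinylfuran-2(5H)-one
Product: 24 (5R)-3-(bromomethyl)-5-vinylfuran-2(5H)-one
Conditions: CBr4, PPh3, CH2Cl2, 0 °C
Reagents that add atoms: carbon tetrabromide, BrC(Br)(Br)Br
Why: Appel bromination converts the primary allylic alcohol to the bromide under neutral conditions, so the base-sensitive γ-vinyl butenolide keeps its configuration.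

**Union and endgame (steps 14–17)**

Step 14
Reactants: 24 (5R)-3-(bromomethyl)-5-vinylfuran-2(5H)-one; 13 (3S)-3,7-dimethyl-4-oxo-3-[(triethylsilyl)oxy]oct-7-enal
Product: 26 (4R,5R)-4-[(1S,3S)-1-hydroxy-3,7-dimethyl-4-oxo-3-[(triethylsilyl)oxy]oct-7-en-1-yl]-3-methylidene-5-vinyloxolan-2-one, via allylzinc bromide 25 (not isolated)
Conditions: Zn dust (activated), THF/sat. aq. NH4Cl 2:1, 0 °C to rt; used without delay
Reagents that add atoms: none
Why: Zinc Barbier allylation at the γ-carbon (C7) of the ring-locked E-allylzinc goes through a Zimmerman–Traxler chair with the aldehyde chain equatorial, on the face opposite the C6 vinyl group; this sets C7 (R, trans to C6) and the 7,8-anti carbinol (8S, the epimer that step 15 inverts), while the aldehyde reacts in preference to the hindered ketone.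

Step 15
Reactants: 26 the (8S)-carbinol from step 14; 27 angelic acid, (2Z)-2-methylbut-2-enoic acid
Product: 28 (1R,3S)-3,7-dimethyl-1-[(2R,3R)-4-methylidene-5-oxo-2-vinyloxolan-3-yl]-4-oxo-3-[(triethylsilyl)oxy]oct-7-en-1-yl (2Z)-2-methylbut-2-enoate
Conditions: PPh3, DIAD, toluene, 0 °C to rt
Reagents that add atoms: none
Why: Mitsunobu esterification displaces the activated C8 oxygen with angelate by SN2 inversion, turning the 8S carbinol into the required 8R ester under neutral conditions that keep the Z ester geometry and do not trigger lactone migration.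

Step 16
Reactants: 28 the angelate diene from step 15
Product: 29 (3aR,4R,6S,10Z,11aR)-6,10-dimethyl-3-methylidene-2,7-dioxo-6-[(triethylsilyl)oxy]-2,3,3a,4,5,6,7,8,9,11a-decahydrocyclodeca[b]furan-4-yl (2Z)-2-methylbut-2-enoate
Conditions: second-generation Hoveyda–Grubbs catalyst RuCl2(H2IMes)(=CH-C6H4-2-OiPr) (15 mol% in two portions), toluene (1 mM), 90 °C, argon sparge
Reagents that add atoms: none
Why: Ring-closing metathesis loads ruthenium on the monosubstituted vinyl group and closes onto the isopropenyl group with loss of ethene; the 10-membered ring forces the new trisubstituted olefin to be Z, and the electron-poor exo-methylene and angelate olefins are poor metathesis partners.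

Step 17
Reactants: 29 the silyl-protected macrocycle from step 16
Product: 30 (3aR,4R,6S,10Z,11aR)-6-hydroxy-6,10-dimethyl-3-methylidene-2,7-dioxo-2,3,3a,4,5,6,7,8,9,11a-decahydrocyclodeca[b]furan-4-yl (2Z)-2-methylbut-2-enoate (target)
Conditions: HF·pyridine, THF, 0 °C to rt
Reagents that add atoms: none
Why: Fluoride-mediated desilylation frees the tertiary alcohol under mildly acidic conditions that spare the α-methylene lactone, the angelate and the α-hydroxy ketone.

## Compound list

1 | (R)-lactic acid | C[C@@H](O)C(=O)O | starting material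
2 | (2R,5R)-2-tert-butyl-5-methyl-1,3-dioxolan-4-one | C[C@H]1O[C@@H](C(C)(C)C)OC1=O | intermediate
3 | allyl bromide | C=CCBr | starting material
4 | lithium (2R)-2-tert-butyl-5-methyl-1,3-dioxol-4-olate (enolate of 2) | CC1=C(O[Li])O[C@H](C(C)(C)C)O1 | intermediate
5 | (2R,5S)-5-allyl-2-tert-butyl-5-methyl-1,3-dioxolan-4-one | C[C@@]1(CC=C)O[C@@H](C(C)(C)C)OC1=O | intermediate
6 | (2R,5S)-2-tert-butyl-5-methyl-5-(2-oxoethyl)-1,3-dioxolan-4-one | C[C@@]1(CC=O)O[C@@H](C(C)(C)C)OC1=O | intermediate
7 | (2R,5S)-2-tert-butyl-5-(2-hydroxyethyl)-5-methyl-1,3-dioxolan-4-one | C[C@@]1(CCO)O[C@@H](C(C)(C)C)OC1=O | intermediate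
8 | (3S)-3-hydroxy-3-methyloxolan-2-one | C[C@]1(O)CCOC1=O | intermediate
9 | (3S)-3-methyl-3-[(triethylsilyl)oxy]oxolan-2-one | C[C@]1(O[Si](CC)(CC)CC)CCOC1=O | intermediate
10 | 4-bromo-2-methylbut-1-ene | C=C(C)CCBr | starting material
11 | (3-methylbut-3-en-1-yl)magnesium bromide | C=C(C)CC[Mg]Br | intermediate
12 | (3S)-1-hydroxy-3,7-dimethyl-3-[(triethylsilyl)oxy]oct-7-en-4-one | C=C(C)CCC(=O)[C@@](C)(O[Si](CC)(CC)CC)CCO | intermediate
13 | (3S)-3,7-dimethyl-4-oxo-3-[(triethylsilyl)oxy]oct-7-enal | C=C(C)CCC(=O)[C@@](C)(O[Si](CC)(CC)CC)CC=O | intermediate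
14 | (5S)-5-(hydroxymethyl)oxolan-2-one | OC[C@@H]1CCC(=O)O1 | starting material
15 | (2S)-5-oxooxolane-2-carbaldehyde | O=C[C@@H]1CCC(=O)O1 | intermediate
16 | (5S)-5-vinyloxolan-2-one | C=C[C@@H]1CCC(=O)O1 | intermediate
17 | lithium (5S)-5-vinyl-4,5-dihydrofuran-2-olate (enolate of 16) | C=C[C@@H]1CC=C(O[Li])O1 | intermediate
18 | (5S)-3-(phenylselanyl)-5-vinyloxolan-2-one, C3 epimer mixture | C=C[C@@H]1CC([Se]c2ccccc2)C(=O)O1 | intermediate
19 | formaldehyde (from paraformaldehyde) | C=O | starting material
20 | lithium (5S)-3-(phenylselanyl)-5-vinyl-4,5-dihydrofuran-2-olate (enolate of 18) | C=C[C@@H]1CC([Se]c2ccccc2)=C(O[Li])O1 | intermediate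
21 | (5S)-3-(hydroxymethyl)-3-(phenylselanyl)-5-vinyloxolan-2-one, C3 epimer mixture | C=C[C@@H]1CC(CO)([Se]c2ccccc2)C(=O)O1 | intermediate
22 | (5S)-3-(hydroxymethyl)-3-(phenylseleninyl)-5-vinyloxolan-2-one | C=C[C@@H]1CC(CO)([Se](=O)c2ccccc2)C(=O)O1 | intermediate
23 | (5R)-3-(hydroxymethyl)-5-vinylfuran-2(5H)-one | C=C[C@@H]1C=C(CO)C(=O)O1 | intermediate
24 | (5R)-3-(bromomethyl)-5-vinylfuran-2(5H)-one | C=C[C@@H]1C=C(CBr)C(=O)O1 | intermediate
25 | bromo{[(5R)-2-oxo-5-vinyl-2,5-dihydrofuran-3-yl]methyl}zinc | C=C[C@@H]1C=C(C[Zn]Br)C(=O)O1 | intermediate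
26 | (4R,5R)-4-[(1S,3S)-1-hydroxy-3,7-dimethyl-4-oxo-3-[(triethylsilyl)oxy]oct-7-en-1-yl]-3-methylidene-5-vinyloxolan-2-one | C=C1C(=O)O[C@H](C=C)[C@H]1[C@@H](O)C[C@](C)(O[Si](CC)(CC)CC)C(=O)CCC(C)=C | intermediate
27 | angelic acid, (2Z)-2-methylbut-2-enoic acid | C/C=C(/C)C(=O)O | starting material
28 | (1R,3S)-3,7-dimethyl-1-[(2R,3R)-4-methylidene-5-oxo-2-vinyloxolan-3-yl]-4-oxo-3-[(triethylsilyl)oxy]oct-7-en-1-yl (2Z)-2-methylbut-2-enoate | C=C1C(=O)O[C@H](C=C)[C@H]1[C@H](OC(=O)/C(C)=C\C)C[C@](C)(O[Si](CC)(CC)CC)C(=O)CCC(C)=C | intermediate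
29 | (3aR,4R,6S,10Z,11aR)-6,10-dimethyl-3-methylidene-2,7-dioxo-6-[(triethylsilyl)oxy]-2,3,3a,4,5,6,7,8,9,11a-decahydrocyclodeca[b]furan-4-yl (2Z)-2-methylbut-2-enoate | C=C1C(=O)O[C@@H]2/C=C(/C)CCC(=O)[C@@](C)(O[Si](CC)(CC)CC)C[C@@H](OC(=O)/C(C)=C\C)[C@@H]12 | intermediate
30 | (3aR,4R,6S,10Z,11aR)-6-hydroxy-6,10-dimethyl-3-methylidene-2,7-dioxo-2,3,3a,4,5,6,7,8,9,11a-decahydrocyclodeca[b]furan-4-yl (2Z)-2-methylbut-2-enoate | C=C1C(=O)O[C@@H]2/C=C(/C)CCC(=O)[C@@](C)(O)C[C@@H](OC(=O)/C(C)=C\C)[C@@H]12 | target

## Step count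

Total step count: 17 (east fragment 7, west fragment 6, union and endgame 4).
Longest linear sequence: 11 steps (steps 1–7, then 14–17); the west branch runs 10 steps to the target (steps 8–13, then 14–17).

## Steps most likely to fail, with fallbacks

Step 16 (ring-closing metathesis to a 10-membered ring with a trisubstituted olefin; oligomerisation or no closure are the likely failures). The fallback changes the substrate that is cyclised and the order of the endgame, not the catalyst. It sets out from 28: HF·pyridine removes the silyl group first and gives the hydroxy ketone diene (1R,3S)-3-hydroxy-3,7-dimethyl-1-[(2R,3R)-4-methylidene-5-oxo-2-vinyloxolan-3-yl]-4-oxooct-7-en-1-yl (2Z)-2-methylbut-2-enoate F1. In F1 the free tertiary hydroxyl can hydrogen-bond to the C1 ketone and the bulky silyl group no longer sits on the chain that must fold. Metathesis of F1 then closes the ring to 30 directly, so the fallback comes back to the route at 30.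

Step 15 (Mitsunobu on a β-branched secondary alcohol with a weakly acidic unsaturated acid; elimination or retention are possible, and the step relies on the 7,8-anti outcome of step 14). The fallback sets C8 in the R configuration in the C–C bond-forming step and esterifies with retention. It sets out from 24 and 13. Bromide 24 with hexabutylditin and Pd2(dba)3 gives the allylstannane (5R)-3-[(tributylstannyl)methyl]-5-vinylfuran-2(5H)-one F2. Addition of F2 to 13 promoted by BF3·OEt2 at −78 °C goes through an open, antiperiplanar transition state and gives the 7,8-syn carbinol (4R,5R)-4-[(1R,3S)-1-hydroxy-3,7-dimethyl-4-oxo-3-[(triethylsilyl)oxy]oct-7-en-1-yl]-3-methylidene-5-vinyloxolan-2-one F3. Yamaguchi esterification of F3 with 27 (2,4,6-trichlorobenzoyl chloride, Et3N, toluene, 80 °C, no DMAP so the Z ester is kept) gives 28, where the fallback comes back to the route.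

Step 6 (single Grignard addition to a lactone; over-addition to the tertiary alcohol is the risk). The fallback goes through a Weinreb amide and sets out from 8. AlMe3 with MeONHMe·HCl opens the lactone to (2S)-2,4-dihydroxy-N-methoxy-N,2-dimethylbutanamide F4. Et3SiOTf and 2,6-lutidine give (2S)-N-methoxy-N,2-dimethyl-2,4-bis[(triethylsilyl)oxy]butanamide F5. Grignard reagent 11 adds once to F5, whose chelated adduct cannot add again, and gives (3S)-3,7-dimethyl-1,3-bis[(triethylsilyl)oxy]oct-7-en-4-one F6. Swern conditions (oxalyl chloride, DMSO, Et3N) cleave the primary silyl ether of F6 and oxidise it in the same operation to 13, where the fallback comes back to the route.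

## Further compounds

F1 | step 16 | (1R,3S)-3-hydroxy-3,7-dimethyl-1-[(2R,3R)-4-methylidene-5-oxo-2-vinyloxolan-3-yl]-4-oxooct-7-en-1-yl (2Z)-2-methylbut-2-enoate | C=C1C(=O)O[C@H](C=C)[C@H]1[C@H](OC(=O)/C(C)=C\C)C[C@](C)(O)C(=O)CCC(C)=C
F2 | step 15 | (5R)-3-[(tributylstannyl)methyl]-5-vinylfuran-2(5H)-one | C=C[C@@H]1C=C(C[Sn](CCCC)(CCCC)CCCC)C(=O)O1
F3 | step 15 | (4R,5R)-4-[(1R,3S)-1-hydroxy-3,7-dimethyl-4-oxo-3-[(triethylsilyl)oxy]oct-7-en-1-yl]-3-methylidene-5-vinyloxolan-2-one | C=C1C(=O)O[C@H](C=C)[C@H]1[C@H](O)C[C@](C)(O[Si](CC)(CC)CC)C(=O)CCC(C)=C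
F4 | step 6 | (2S)-2,4-dihydroxy-N-methoxy-N,2-dimethylbutanamide | CON(C)C(=O)[C@@](C)(O)CCO
F5 | step 6 | (2S)-N-methoxy-N,2-dimethyl-2,4-bis[(triethylsilyl)oxy]butanamide | CON(C)C(=O)[C@@](C)(O[Si](CC)(CC)CC)CCO[Si](CC)(CC)CC
F6 | step 6 | (3S)-3,7-dimethyl-1,3-bis[(triethylsilyl)oxy]oct-7-en-4-one | C=C(C)CCC(=O)[C@@](C)(O[Si](CC)(CC)CC)CCO[Si](CC)(CC)CC
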